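A direct plan would build the phloroglucinol ring by a [3+3] double C-acylation: a γ-prenylated 1-phenylbutane-1,3-dione A1 would be converted into its 1,3-bis(trimethylsilyloxy)diene A2, and A2 would be condensed with 2-prenylmalonyl dichloride A3 under silyl triflate catalysis. Its weakest steps would be the ring-forming double acylation (no precedent with a malonyl dichloride; O-acylation to lactones and loss of HCl from A3 would compete), the chlorination that would give A3 (an α-substituted malonyl chloride that would be prone to ketene formation and to HCl addition at the prenyl alkene), and the double silylation to A2, a hydrolytically labile diene that would have to be used crude.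

The ring alternates oxygen-bearing carbons (C2, C4, C6) with carbon-substituted ones (C1 benzoyl, C3 and C5 prenyl): the pattern of a head-to-tail trimer of three ketene units, and with all three oxygens ending as OH any alternating assembly gives the same compound. The route therefore unites a ketene that carries the benzoyl group as its dioxolane (C6, C1) with two molecules of one prenyl siloxyalkyne (C2–C3, C4–C5). A [2+2] cycloaddition gives a cyclobutenone, and a Danheiser benzannulation with the second alkyne closes the hexasubstituted ring by 6π electrocyclisation, every substituent in place. Malonyl chloride, bis(silyl enol ether) and acylative ring closure all disappear.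

Key step: step 6

Remark: ring atoms are labelled as in the target (C1 benzoyl; C2, C4, C6 hydroxyl; C3, C5 prenyl); 13, 15 and 17 are racemic, and their stereocentres vanish on aromatisation.

Step 1
Reactants: 1 ethynylmagnesium bromide; 2 1-bromo-3-methylbut-2-ene (prenyl bromide)
Product: 3 5-methylhex-4-en-1-yne
Conditions: 1 (1.2 equiv), CuCl (5 mol %), THF, 0 °C → rt; careful distillation
Reagents that add atoms: none
Why: CuCl-catalysed SN2 coupling of an alkynyl Grignard reagent with a primary allylic bromide, in which the alkynylcopper species attacks the unhindered CH2 terminus of 2 and so should give the skipped 1,4-enyne rather than the SN2′ isomer.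

Step 2
Reactants: 3 5-methylhex-4-en-1-yne
Product: 6 triisopropyl[(5-methylhex-4-en-1-yn-1-yl)oxy]silane, via lithium acetylide 4 (not isolated), via lithium ynolate 5 (not isolated)
Conditions: n-BuLi (1.05 equiv), THF, −78 °C; LiOOt-Bu [from anhydrous t-BuOOH (1.1 equiv) and LiN(SiMe3)2 (1.1 equiv), THF, −78 °C], −78 → 0 °C; i-Pr3SiOTf (1.3 equiv), −78 → 0 °C; filtration through neutral alumina (hexane)
Reagents that add atoms: tert-butyl hydroperoxide, CC(C)(C)OO; triisopropylsilyl trifluoromethanesulfonate, CC(C)[Si](C(C)C)(C(C)C)OS(=O)(=O)C(F)(F)F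
Why: n-BuLi removes only the sp C–H, acetylide 4 attacks the peroxide oxygen of LiOOt-Bu to give ynolate 5 (oxidation of a lithium acetylide with lithium tert-butyl peroxide), and the bulky silyl triflate silylates 5 on oxygen, the established preparation of siloxyalkynes, while the isolated trisubstituted alkene is inert to the peroxide.

Step 3
Reactants: 7 ethyl 3-oxo-3-phenylpropanoate (ethyl benzoylacetate); 8 ethane-1,2-diol
Product: 9 ethyl 2-(2-phenyl-1,3-dioxolan-2-yl)acetate
Conditions: 8 (3 equiv), p-TsOH·H2O (5 mol %), toluene, reflux, Dean–Stark trap; NaHCO3 work-up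
Reagents that add atoms: none
Why: Acid-catalysed ketalisation with azeotropic removal of water masks the benzoyl carbonyl, so that the ketene made later is a simple aldoketene and not an acylketene, which would add a siloxyalkyne in the [4+2] mode.

Step 4
Reactants: 9 ethyl 2-(2-phenyl-1,3-dioxolan-2-yl)acetate
Product: 10 potassium 2-(2-phenyl-1,3-dioxolan-2-yl)acetate
Conditions: KOH (1.00 equiv), EtOH, rt; evaporation, toluene azeotrope, drying in vacuo
Reagents that add atoms: potassium hydroxide, [K+].[OH-]
Why: Saponification (BAc2) with exactly one equivalent of KOH gives the dry potassium carboxylate directly, so that the acid-labile dioxolane never meets a mineral acid.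

Step 5
Reactants: 10 potassium 2-(2-phenyl-1,3-dioxolan-2-yl)acetate; 6 triisopropyl[(5-methylhex-4-en-1-yn-1-yl)oxy]silane
Product: 13 2-(3-methylbut-2-en-1-yl)-4-(2-phenyl-1,3-dioxolan-2-yl)-3-(triisopropylsilyloxy)cyclobut-2-en-1-one, via acid chloride 11 (not isolated), via ketene 12 (not isolated)
Conditions: 10 (1.3 equiv), (COCl)2 (1.25 equiv), pyridine (cat.), Et2O, 0 °C → rt; the decanted solution added slowly to 6 (1.0 equiv) and Et3N (1.6 equiv) in toluene, 0 °C → rt; filtration under argon, concentration; used crude
Reagents that add atoms: none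
Why: The potassium salt and oxalyl chloride give acid chloride 11 without free HCl, Et3N dehydrochlorinates 11 to aldoketene 12, and 12 undergoes the known [2+2] cycloaddition of ketenes with siloxyalkynes, the oxygen-free alkyne carbon adding to the ketene carbonyl carbon (relay bond C3–C6) and the ring closing at C1–C2 to give the 3-siloxycyclobutenone with head-to-tail regiochemistry; the ring CH of 13 is a racemic centre that is lost in step 6.

Step 6
Reactants: 13 2-(3-methylbut-2-en-1-yl)-4-(2-phenyl-1,3-dioxolan-2-yl)-3-(triisopropylsilyloxy)cyclobut-2-en-1-one; 6 triisopropyl[(5-methylhex-4-en-1-yn-1-yl)oxy]silane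
Product: 18 2,4-bis(3-methylbut-2-en-1-yl)-6-(2-phenyl-1,3-dioxolan-2-yl)-3,5-bis(triisopropylsilyloxy)phenol, via vinylketene 14 (not isolated), via alkenylcyclobutenone 15 (not isolated), via dienylketene 16 (not isolated), via cyclohexadienone 17 (not isolated)
Conditions: 6 (1.5 equiv), degassed toluene (0.3 M), sealed tube, 80 °C, then 110 °C; chromatography on Et3N-deactivated silica
Reagents that add atoms: none
Why: Danheiser benzannulation: 13 opens thermally (conrotatory 4π, cleaving C1–C6, the dioxolanyl group rotating outward) to vinylketene 14, whose ketene carbon C6 is attacked by the carbon of 6 remote from oxygen, and [2+2] closure (new bonds C5–C6 and C3–C4) gives 15. 15 opens in turn (cleaving the relay bond C3–C6) to dienylketene 16, and the six-membered ring is closed between C1 and C6 by disrotatory 6π electrocyclisation to cyclohexadienone 17, which tautomerises to 18; the two four-membered rings are only relays. The reaction type is the known benzannulation of cyclobutenones with hetero-substituted alkynes. No stereocentre survives, since the sp3 centres of 13, 15 and 17 are racemic and end as aromatic carbons. The selectivity needed is the head-to-tail union of ketene and alkyne, secured by the polarisation of the siloxyalkyne (its oxygen-free carbon is the nucleophile, the ketene carbon the electrophile); reversible opening of 15 funnels both alkene geometries into the one dienylketene able to cyclise. Because the three carbon substituents end on alternate ring atoms and every oxygen becomes OH, the result does not depend on which alternate position carries the masked benzoyl group.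

Step 7
Reactants: 18 2,4-bis(3-methylbut-2-en-1-yl)-6-(2-phenyl-1,3-dioxolan-2-yl)-3,5-bis(triisopropylsilyloxy)phenol
Product: 20 clusiaphenone B, via triol ketal 19 (not isolated)
Conditions: Bu4NF (2.2 equiv), THF, 0 °C, argon; then 0.5 M aqueous HCl to pH 2, 0 °C → rt
Reagents that add atoms: water, O
Why: Fluoride cleaves both aryl silyl ethers (desilylation), and the dioxolane of 19, whose oxocarbenium ion is stabilised by the 2,4,6-trihydroxyphenyl ring, undergoes acid-catalysed ketal hydrolysis in cold dilute acid far faster than a prenyl group cyclises onto a neighbouring phenol, giving the hydrogen-bonded acylphloroglucinol.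

**Compound list**

1 | ethynylmagnesium bromide | C#C[Mg]Br | starting material
2 | 1-bromo-3-methylbut-2-ene (prenyl bromide) | CC(C)=CCBr | starting material
3 | 5-methylhex-4-en-1-yne | CC(C)=CCC#C | intermediate
4 | lithium 5-methylhex-4-en-1-yn-1-ide | [Li]C#CCC=C(C)C | intermediate
5 | lithium 5-methylhex-4-en-1-yn-1-olate | [Li]OC#CCC=C(C)C | intermediate
6 | triisopropyl[(5-methylhex-4-en-1-yn-1-yl)oxy]silane | CC(C)=CCC#CO[Si](C(C)C)(C(C)C)C(C)C | intermediate
7 | ethyl 3-oxo-3-phenylpropanoate (ethyl benzoylacetate) | CCOC(=O)CC(=O)c1ccccc1 | starting material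
8 | ethane-1,2-diol | OCCO | starting material
9 | ethyl 2-(2-phenyl-1,3-dioxolan-2-yl)acetate | CCOC(=O)CC1(c2ccccc2)OCCO1 | intermediate
10 | potassium 2-(2-phenyl-1,3-dioxolan-2-yl)acetate | [K+].[O-]C(=O)CC1(c2ccccc2)OCCO1 | intermediate
11 | 2-(2-phenyl-1,3-dioxolan-2-yl)acetyl chloride | O=C(Cl)CC1(c2ccccc2)OCCO1 | intermediate
12 | 2-(2-phenyl-1,3-dioxolan-2-yl)ethen-1-one (ketene) | O=C=CC1(c2ccccc2)OCCO1 | intermediate
13 | 2-(3-methylbut-2-en-1-yl)-4-(2-phenyl-1,3-dioxolan-2-yl)-3-(triisopropylsilyloxy)cyclobut-2-en-1-one (racemic) | O=C1C(CC=C(C)C)=C(O[Si](C(C)C)(C(C)C)C(C)C)C1C3(c2ccccc2)OCCO3 | intermediate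
14 | (3Z)-2-(3-methylbut-2-en-1-yl)-4-(2-phenyl-1,3-dioxolan-2-yl)-3-(triisopropylsilyloxy)buta-1,3-dien-1-one | O=C=C(CC=C(C)C)/C(O[Si](C(C)C)(C(C)C)C(C)C)=C/C1(c2ccccc2)OCCO1 | intermediate
15 | 2,4-bis(3-methylbut-2-en-1-yl)-4-[(Z)-2-(2-phenyl-1,3-dioxolan-2-yl)-1-(triisopropylsilyloxy)ethenyl]-3-(triisopropylsilyloxy)cyclobut-2-en-1-one (racemic) | O=C1C(CC=C(C)C)=C(O[Si](C(C)C)(C(C)C)C(C)C)C1(CC=C(C)C)/C(O[Si](C(C)C)(C(C)C)C(C)C)=C/C3(c2ccccc2)OCCO3 | intermediate
16 | (3E,5Z)-2,4-bis(3-methylbut-2-en-1-yl)-6-(2-phenyl-1,3-dioxolan-2-yl)-3,5-bis(triisopropylsilyloxy)hexa-1,3,5-trien-1-one | O=C=C(CC=C(C)C)/C(O[Si](C(C)C)(C(C)C)C(C)C)=C(CC=C(C)C)\C(O[Si](C(C)C)(C(C)C)C(C)C)=C\C1(c2ccccc2)OCCO1 | intermediate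
17 | 2,4-bis(3-methylbut-2-en-1-yl)-6-(2-phenyl-1,3-dioxolan-2-yl)-3,5-bis(triisopropylsilyloxy)cyclohexa-2,4-dien-1-one (racemic) | O=C1C(CC=C(C)C)=C(O[Si](C(C)C)(C(C)C)C(C)C)C(CC=C(C)C)=C(O[Si](C(C)C)(C(C)C)C(C)C)C1C3(c2ccccc2)OCCO3 | intermediate
18 | 2,4-bis(3-methylbut-2-en-1-yl)-6-(2-phenyl-1,3-dioxolan-2-yl)-3,5-bis(triisopropylsilyloxy)phenol | Oc1c(CC=C(C)C)c(O[Si](C(C)C)(C(C)C)C(C)C)c(CC=C(C)C)c(O[Si](C(C)C)(C(C)C)C(C)C)c1C3(c2ccccc2)OCCO3 | intermediate
19 | 2,4-bis(3-methylbut-2-en-1-yl)-6-(2-phenyl-1,3-dioxolan-2-yl)benzene-1,3,5-triol | Oc1c(CC=C(C)C)c(O)c(CC=C(C)C)c(O)c1C3(c2ccccc2)OCCO3 | intermediate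
20 | clusiaphenone B, phenyl[2,4,6-trihydroxy-3,5-bis(3-methylbut-2-en-1-yl)phenyl]methanone | CC(C)=CCc1c(O)c(CC=C(C)C)c(O)c(C(=O)c2ccccc2)c1O | target

Total step count: 7. Longest linear sequence: 5 steps (steps 1, 2, 5, 6, 7; the branch through steps 3 and 4 is equally long).

Steps most likely to fail:

Step 6 (benzannulation). The donor-stabilised 3-siloxycyclobutenone may open too slowly. At the temperature then needed the vinylketene could be lost by self-condensation or by acylating the phenol already formed, and the 6π closure at the terminus that bears the quaternary dioxolanyl carbon may lag behind. Fallback: the ring would be bought instead of built. Setting out from 2, commercial (2,4,6-trihydroxyphenyl)(phenyl)methanone F1 would be C-prenylated twice with 2 in aqueous KOH at 0 °C (C-alkylation of the phloroglucinol phenoxide in water). This comes back to the route at 20, at the price of a separation from mono-, tri- and O-prenylated material.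

Step 5 (ketene cycloaddition). Ketene 12 may dimerise, or the dioxolane may open by β-elimination during dehydrochlorination, faster than 6 intercepts the ketene. Fallback: the roles would be exchanged so that the masked benzoyl group travels on the alkyne and no ketal-bearing ketene is needed. Setting out from 6, 5-methylhex-4-enoyl chloride F2 and Et3N would give 5-methylhexa-1,4-dien-1-one F3 (prenylketene), whose [2+2] cycloaddition with 6 should give 2,4-bis(3-methylbut-2-en-1-yl)-3-(triisopropylsilyloxy)cyclobut-2-en-1-one F4. Methyl 2-phenyl-1,3-dioxolane-2-carboxylate F5 (from methyl benzoylformate and 8) would be converted by Kowalski ester homologation (CH2Br2, lithium 2,2,6,6-tetramethylpiperidide, then n-BuLi) and O-silylation with i-Pr3SiOTf into triisopropyl{[(2-phenyl-1,3-dioxolan-2-yl)ethynyl]oxy}silane F6. The Danheiser benzannulation of F4 with F6 comes back to the route at 18.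

Step 2 (ynolate formation). Oxygen transfer from LiOOt-Bu to acetylide 4 may be slow or incomplete, leaving alkyne that is hard to separate from the sensitive siloxyalkyne. Fallback: ynolate 5 would be reached by C–C bond formation instead of oxidation. Setting out from 2, palladium-catalysed ethoxycarbonylation (CO, EtOH, Pd(OAc)2, PPh3, i-Pr2NEt) would give ethyl 4-methylpent-3-enoate F7. Its Kowalski ester homologation (CH2Br2, lithium 2,2,6,6-tetramethylpiperidide, then n-BuLi) comes back to the route at 5, before the silylation.

Further compounds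
F1 | step 6 | (2,4,6-trihydroxyphenyl)(phenyl)methanone | O=C(c1ccccc1)c1c(O)cc(O)cc1O
F2 | step 5 | 5-methylhex-4-enoyl chloride | CC(C)=CCCC(=O)Cl
F3 | step 5 | 5-methylhexa-1,4-dien-1-one (prenylketene) | CC(C)=CCC=C=O
F4 | step 5 | 2,4-bis(3-methylbut-2-en-1-yl)-3-(triisopropylsilyloxy)cyclobut-2-en-1-one (racemic) | O=C1C(CC=C(C)C)=C(O[Si](C(C)C)(C(C)C)C(C)C)C1CC=C(C)C
F5 | step 5 | methyl 2-phenyl-1,3-dioxolane-2-carboxylate | COC(=O)C1(c2ccccc2)OCCO1
F6 | step 5 | triisopropyl{[(2-phenyl-1,3-dioxolan-2-yl)ethynyl]oxy}silane | CC(C)[Si](C(C)C)(C(C)C)OC#CC1(c2ccccc2)OCCO1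
F7 | step 2 | ethyl 4-methylpent-3-enoate | CCOC(=O)CC=C(C)C
A1 | direct plan | 7-methyl-1-phenyloct-6-ene-1,3-dione | CC(C)=CCCC(=O)CC(=O)c1ccccc1
A2 | direct plan | (1Z,3Z)-7-methyl-1-phenyl-1,3-bis(trimethylsilyloxy)octa-1,3,6-triene | C[Si](C)(C)O/C(c1ccccc1)=C\C(O[Si](C)(C)C)=C\CC=C(C)C
A3 | direct plan | 2-(3-methylbut-2-en-1-yl)malonyl dichloride | CC(C)=CCC(C(=O)Cl)C(=O)Cl
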